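In ring A of hierochin B the two oxygenated carbons C7a and C7 are neighbours and C7a is flanked on its other side by C3a, which carries C3: this is what a cyclohexane-1,2-dione alkylated next to one carbonyl becomes on aromatisation. The dihydrofuran ring is therefore cut at C3–C3a and O1–C7a and built on the non-aromatic dione. In one pot the dione enol adds to an enantiopure γ-silyloxy nitroalkene (C3–C3a, creating C3) and the unmasked C2 hydroxyl condenses with the adjacent carbonyl (O1–C7a), closing a bicyclic enol ether. The precursors are cyclohexane-1,2-dione and the (S,E)-nitroalkene from veratraldehyde; aromatisation and the C5 side chain follow.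

Key step: step 5

Remark: the C2 silyl ether is cleaved with acetic acid-buffered fluoride, not by protic acid alone, so that desilylation does not depend on conditions that ionise the veratryl C–O bond; the catalyst antipode that delivers 3R is to be fixed in a test run; (E)-3-iodoprop-2-en-1-ol is taken as a catalogue compound.

Step 1
Reactants: 1 3,4-dimethoxybenzaldehyde; 2 vinylmagnesium bromide
Product: 3 rac-1-(3,4-dimethoxyphenyl)prop-2-en-1-ol
Conditions: THF, 0 °C; then aq. NH4Cl
Reagents that add atoms: none
Why: Grignard 1,2-addition to the aldehyde should give the racemic allylic alcohol, whose stereocentre is sorted in step 2.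

Step 2
Reactants: 3 rac-1-(3,4-dimethoxyphenyl)prop-2-en-1-ol
Product: 4 (S)-1-(3,4-dimethoxyphenyl)prop-2-en-1-ol
Conditions: immobilised Candida antarctica lipase B, vinyl acetate, MTBE, 30 °C, stopped slightly past half conversion
Reagents that add atoms: none
Why: Lipase-catalysed kinetic resolution by transesterification is expected to acylate the R alcohol (aryl as large, vinyl as medium group) and leave the S alcohol, which fixes C2 of the target.

Step 3
Reactants: 4 (S)-1-(3,4-dimethoxyphenyl)prop-2-en-1-ol
Product: 5 (S)-tert-butyl{[1-(3,4-dimethoxyphenyl)allyl]oxy}dimethylsilane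
Conditions: TBSCl, imidazole, DMF, 23 °C
Reagents that add atoms: tert-butyldimethylsilyl chloride, CC(C)(C)[Si](C)(C)Cl
Why: Imidazole-promoted O-silylation leaves the stereocentre untouched, and the bulky group should later hold the allylic C–H in the plane of the nitroalkene, out of alignment for γ-deprotonation.

Step 4
Reactants: 5 (S)-tert-butyl{[1-(3,4-dimethoxyphenyl)allyl]oxy}dimethylsilane
Product: 6 (S,E)-tert-butyl{[1-(3,4-dimethoxyphenyl)-3-nitroallyl]oxy}dimethylsilane
Conditions: AgNO2, TEMPO (0.4 equiv), 4 Å MS, 1,2-dichloroethane, 70 °C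
Reagents that add atoms: silver nitrite, [Ag+].[O-]N=O
Why: Radical nitration of a terminal alkene, in which NO2 from AgNO2 adds to the CH2 terminus and TEMPO removes the hydrogen next to the nitro group, should give the E-nitroalkene without touching the adjacent stereocentre.

Step 5
Reactants: 6 (S,E)-tert-butyl{[1-(3,4-dimethoxyphenyl)-3-nitroallyl]oxy}dimethylsilane; 7 cyclohexane-1,2-dione
Product: 11 (2S,3R)-2-(3,4-dimethoxyphenyl)-3-(nitromethyl)-3,4,5,6-tetrahydrobenzofuran-7(2H)-one, via silylated Michael adduct 8 (not isolated), via hydroxy enol 9 (not isolated), via cyclic hemiketal 10 (not isolated)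
Conditions: 7 (1.5 equiv), cinchona squaramide (quinine-derived 3,5-bis(trifluoromethyl)phenyl squaramide or its quinidine-derived pseudo-enantiomer, whichever delivers 3R; 5 mol%), CH2Cl2, −20 °C; then Bu4NF/AcOH, THF, 0 → 23 °C; then TsOH·H2O, 40 °C
Reagents that add atoms: none
Why: Proposed new method: the squaramide binds the nitro group through hydrogen bonds while its tertiary amine deprotonates the enol of 7, whose α-carbon (the future C3a) adds to the nitroalkene carbon next to C2 to give 8; the closest known reactions are the amine-catalysed Michael addition of cyclohexane-1,2-dione to nitroalkenes and the acid-catalysed formation of enol ethers from 1,2-diones and alcohols, which have not been run as one sequence on a γ-oxygenated nitroalkene. Acetic acid-buffered fluoride then frees the C2 hydroxyl (9) in a medium that still contains mild bases, so that the nitro-aldol closure of the adduct onto the C7 carbonyl, the usual follow-up of such adducts, remains reversible. The hydroxyl adds to the C7a carbonyl in a 5-exo-trig closure (10), and TsOH removes water irreversibly, placing the new C3a=C7a enol ether in conjugation with the C7 ketone and draining all equilibria into 11. C3, the only new stereocentre, is set by the face of the nitroalkene that the catalyst exposes (reagent control, which has to reinforce or override the 1,2-induction from C2), whereas C2 is carried over from 6 because the ring oxygen attacks the carbonyl and the C2–O bond stays intact. The step needs closure at C7a and not at C7, which the substrate secures because only C7a gives a fused five-membered ring that can dehydrate, attack at C7 leading to a bridged hemiketal that cannot. A small excess of acid in THF should leave the veratryl C2–O bond un-ionised, and ionisation followed by re-closure through the enol oxygen would in any case return the trans isomer as long as C3 is fixed.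

Step 6
Reactants: 11 (2S,3R)-2-(3,4-dimethoxyphenyl)-3-(nitromethyl)-3,4,5,6-tetrahydrobenzofuran-7(2H)-one
Product: 12 (2S,3R)-2-(3,4-dimethoxyphenyl)-3-(nitromethyl)-2,3-dihydrobenzofuran-7-ol
Conditions: Pd(OCOCF3)2 (5 mol%), 2-(dimethylamino)pyridine (10 mol%), TsOH·H2O (20 mol%), O2 (1 atm), DMSO, 80 °C
Reagents that add atoms: none
Why: Palladium-catalysed aerobic dehydrogenation of a cyclohexenone to a phenol (α-palladation at C6, β-hydride elimination from C5, tautomerisation of the dienone, O2 returning the metal to divalent palladium) should aromatise ring A while C2 and C3 lie outside the enolisable positions.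

Step 7
Reactants: 12 (2S,3R)-2-(3,4-dimethoxyphenyl)-3-(nitromethyl)-2,3-dihydrobenzofuran-7-ol
Product: 13 (2S,3R)-2-(3,4-dimethoxyphenyl)-7-methoxy-3-(nitromethyl)-2,3-dihydrobenzofuran
Conditions: MeI, K2CO3, acetone, 23 °C
Reagents that add atoms: iodomethane, CI
Why: Williamson O-methylation should be selective because the phenoxide forms at once and is far more nucleophilic towards MeI than the slowly formed nitronate of the CH2NO2 group.

Step 8
Reactants: 13 (2S,3R)-2-(3,4-dimethoxyphenyl)-7-methoxy-3-(nitromethyl)-2,3-dihydrobenzofuran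
Product: 14 (2S,3S)-2-(3,4-dimethoxyphenyl)-7-methoxy-2,3-dihydrobenzofuran-3-carboxylic acid
Conditions: NaNO2, AcOH, DMSO, 35 °C
Reagents that add atoms: sodium nitrite, [Na+].[O-]N=O; water, O (oxygen donors for the carboxyl group)
Why: Nitrite-mediated oxidation of a primary nitroalkane to the carboxylic acid (nitrosation to a nitrolic acid, loss of nitrous acid to a nitrile oxide, hydration and nitrosative cleavage) is a Nef-type conversion under weak acid in which C3–H is not enolised, so the trans arrangement should be kept (the C3 descriptor becomes S only through the priority rules).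

Step 9
Reactants: 14 (2S,3S)-2-(3,4-dimethoxyphenyl)-7-methoxy-2,3-dihydrobenzofuran-3-carboxylic acid
Product: 15 [(2S,3R)-2-(3,4-dimethoxyphenyl)-7-methoxy-2,3-dihydrobenzofuran-3-yl]methanol
Conditions: BH3·SMe2, THF, 0 → 23 °C; then H2O
Reagents that add atoms: none
Why: Chemoselective borane reduction of the carboxylic acid through an acyloxyborane should give the primary alcohol without base, so C3 keeps its configuration.

Step 10
Reactants: 15 [(2S,3R)-2-(3,4-dimethoxyphenyl)-7-methoxy-2,3-dihydrobenzofuran-3-yl]methanol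
Product: 17 [(2S,3R)-2-(3,4-dimethoxyphenyl)-7-methoxy-5-(4,4,5,5-tetramethyl-1,3,2-dioxaborolan-2-yl)-2,3-dihydrobenzofuran-3-yl]methanol, via bis-borylated ester 16 (not isolated)
Conditions: [Ir(OMe)(cod)]2 (2 mol%), 4,4'-di-tert-butyl-2,2'-bipyridine (4 mol%), B2pin2 (1.6 equiv), THF, 70 °C; then MeOH
Reagents that add atoms: bis(pinacolato)diboron, CC1(C)OB(OC1(C)C)B1OC(C)(C)C(C)(C)O1
Why: Iridium-catalysed, sterically governed aromatic C–H borylation should select C5, the only aromatic C–H without an ortho substituent (C4 is next to C3a, C6 next to OMe, and every C–H of the veratryl ring has an ortho neighbour), while the hydroxyl is O-borylated in the flask and released again by methanol.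

Step 11
Reactants: 17 [(2S,3R)-2-(3,4-dimethoxyphenyl)-7-methoxy-5-(4,4,5,5-tetramethyl-1,3,2-dioxaborolan-2-yl)-2,3-dihydrobenzofuran-3-yl]methanol; 18 (E)-3-iodoprop-2-en-1-ol
Product: 19 hierochin B, (E)-3-[(2S,3R)-2-(3,4-dimethoxyphenyl)-3-(hydroxymethyl)-7-methoxy-2,3-dihydrobenzofuran-5-yl]prop-2-en-1-ol
Conditions: 18 (1.3 equiv), PdCl2(dppf) (5 mol%), K3PO4, THF/H2O, 50 °C
Reagents that add atoms: none
Why: Suzuki–Miyaura coupling (oxidative addition of zerovalent palladium to the vinyl iodide with retention of the E geometry, phosphate-assisted transmetalation of the aryl boronate, reductive elimination) should attach the allylic alcohol side chain at C5 with both free hydroxyls tolerated.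

Compound list
1 | 3,4-dimethoxybenzaldehyde (veratraldehyde) | COc1ccc(C=O)cc1OC | starting material
2 | vinylmagnesium bromide | C=C[Mg]Br | starting material
3 | rac-1-(3,4-dimethoxyphenyl)prop-2-en-1-ol | COc1ccc(C(O)C=C)cc1OC | intermediate
4 | (S)-1-(3,4-dimethoxyphenyl)prop-2-en-1-ol | COc1ccc([C@@H](O)C=C)cc1OC | intermediate
5 | (S)-tert-butyl{[1-(3,4-dimethoxyphenyl)allyl]oxy}dimethylsilane | COc1ccc([C@@H](O[Si](C)(C)C(C)(C)C)C=C)cc1OC | intermediate
6 | (S,E)-tert-butyl{[1-(3,4-dimethoxyphenyl)-3-nitroallyl]oxy}dimethylsilane | COc1ccc([C@@H](O[Si](C)(C)C(C)(C)C)/C=C/[N+](=O)[O-])cc1OC | intermediate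
7 | cyclohexane-1,2-dione | O=C1CCCCC1=O | starting material
8 | 3-[(1S,2R)-1-[(tert-butyldimethylsilyl)oxy]-1-(3,4-dimethoxyphenyl)-3-nitropropan-2-yl]-2-hydroxycyclohex-2-en-1-one (formed in the flask, not isolated) | COc1ccc([C@@H](O[Si](C)(C)C(C)(C)C)[C@@H](C[N+](=O)[O-])C2=C(O)C(=O)CCC2)cc1OC | intermediate
9 | 3-[(1S,2R)-1-(3,4-dimethoxyphenyl)-1-hydroxy-3-nitropropan-2-yl]-2-hydroxycyclohex-2-en-1-one (formed in the flask, not isolated) | COc1ccc([C@@H](O)[C@@H](C[N+](=O)[O-])C2=C(O)C(=O)CCC2)cc1OC | intermediate
10 | (2S,3R)-2-(3,4-dimethoxyphenyl)-7a-hydroxy-3-(nitromethyl)hexahydrobenzofuran-7(2H)-one (transient; C3a and C7a unassigned; not isolated) | COc1ccc([C@H]2OC3(O)C(CCCC3=O)[C@@H]2C[N+](=O)[O-])cc1OC | intermediate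
11 | (2S,3R)-2-(3,4-dimethoxyphenyl)-3-(nitromethyl)-3,4,5,6-tetrahydrobenzofuran-7(2H)-one (trans) | COc1ccc([C@H]2OC3=C(CCCC3=O)[C@@H]2C[N+](=O)[O-])cc1OC | intermediate
12 | (2S,3R)-2-(3,4-dimethoxyphenyl)-3-(nitromethyl)-2,3-dihydrobenzofuran-7-ol | COc1ccc([C@H]2Oc3c(O)cccc3[C@@H]2C[N+](=O)[O-])cc1OC | intermediate
13 | (2S,3R)-2-(3,4-dimethoxyphenyl)-7-methoxy-3-(nitromethyl)-2,3-dihydrobenzofuran | COc1ccc([C@H]2Oc3c(OC)cccc3[C@@H]2C[N+](=O)[O-])cc1OC | intermediate
14 | (2S,3S)-2-(3,4-dimethoxyphenyl)-7-methoxy-2,3-dihydrobenzofuran-3-carboxylic acid (trans) | COc1ccc([C@H]2Oc3c(OC)cccc3[C@@H]2C(=O)O)cc1OC | intermediate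
15 | [(2S,3R)-2-(3,4-dimethoxyphenyl)-7-methoxy-2,3-dihydrobenzofuran-3-yl]methanol | COc1ccc([C@H]2Oc3c(OC)cccc3[C@@H]2CO)cc1OC | intermediate
16 | 2-{[(2S,3R)-2-(3,4-dimethoxyphenyl)-7-methoxy-5-(4,4,5,5-tetramethyl-1,3,2-dioxaborolan-2-yl)-2,3-dihydrobenzofuran-3-yl]methoxy}-4,4,5,5-tetramethyl-1,3,2-dioxaborolane (formed in the flask, not isolated) | COc1ccc([C@H]2Oc3c(OC)cc(B4OC(C)(C)C(C)(C)O4)cc3[C@@H]2COB2OC(C)(C)C(C)(C)O2)cc1OC | intermediate
17 | [(2S,3R)-2-(3,4-dimethoxyphenyl)-7-methoxy-5-(4,4,5,5-tetramethyl-1,3,2-dioxaborolan-2-yl)-2,3-dihydrobenzofuran-3-yl]methanol | COc1ccc([C@H]2Oc3c(OC)cc(B4OC(C)(C)C(C)(C)O4)cc3[C@@H]2CO)cc1OC | intermediate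
18 | (E)-3-iodoprop-2-en-1-ol | OC/C=C/I | starting material
19 | hierochin B, (E)-3-[(2S,3R)-2-(3,4-dimethoxyphenyl)-3-(hydroxymethyl)-7-methoxy-2,3-dihydrobenzofuran-5-yl]prop-2-en-1-ol | COc1ccc([C@H]2Oc3c(OC)cc(/C=C/CO)cc3[C@@H]2CO)cc1OC | target

Total steps: 11. Longest linear sequence: 11 steps (1 to 19); 7 and 18 enter as purchased partners.

Steps most likely to fail

Step 5. The Michael adduct may be diverted into the intramolecular nitro-aldol bicycle and fail to reopen before the medium turns acidic. The catalyst may not override the substrate's own facial bias at C3, and the nitroalkene may lose its C2 configuration through γ-deprotonation by the amine. A cis isomer, if formed, would be removed by chromatography at 11. The fallback uses known reaction types and sets out from 7 and 6. Compound 7 is mono-ketalised with ethylene glycol (TsOH, benzene, azeotropic removal of water) to 1,4-dioxaspiro[4.5]decan-6-one F1. F1 can enolise only at the future C3a and offers no second carbonyl for a nitro-aldol reaction. F1 is added to 6 by enamine catalysis (chiral primary amine–thiourea derived from trans-cyclohexane-1,2-diamine, PhCO2H, toluene, 23 °C), the standard ketone-to-nitroalkene Michael addition, which should give (R)-7-[(1S,2R)-1-[(tert-butyldimethylsilyl)oxy]-1-(3,4-dimethoxyphenyl)-3-nitropropan-2-yl]-1,4-dioxaspiro[4.5]decan-6-one F2. The ring stereocentre of F2 is lost later and is of no consequence. Desilylation (Bu4NF/AcOH, THF) gives (R)-7-[(1S,2R)-1-(3,4-dimethoxyphenyl)-1-hydroxy-3-nitropropan-2-yl]-1,4-dioxaspiro[4.5]decan-6-one F3. TsOH·H2O in wet acetone at 40 °C should then cyclodehydrate the γ-hydroxy ketone and hydrolyse the ketal, and the route is rejoined at 11.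

Step 6. α-Palladation of the α-alkoxy enone may be slow, the nitroalkyl group may inhibit the catalyst, or the electron-rich phenol may be oxidised further. The fallback sets out from 11. Acid-mediated α-selenenylation at C6 with PhSeCl (EtOAc, 23 °C) should give (2S,3R)-2-(3,4-dimethoxyphenyl)-3-(nitromethyl)-6-(phenylselanyl)-3,4,5,6-tetrahydrobenzofuran-7(2H)-one F4 as a mixture at C6. Oxidation with H2O2/pyridine (CH2Cl2, 0 °C) then triggers selenoxide syn-elimination from either C6 epimer. The resulting cross-conjugated dienone tautomerises to the phenol, and the route is rejoined at 12.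

Step 8. Nitrous acid-derived species may nitrosate or nitrate the two electron-rich arenes, or the sequence may stall before the carboxylic acid. The fallback sets out from 13 and uses a reductive Nef reaction. The nitronate (NaOMe, MeOH) is added to aqueous TiCl3 buffered with NH4OAc at 0 °C, which should give (2S,3S)-2-(3,4-dimethoxyphenyl)-7-methoxy-2,3-dihydrobenzofuran-3-carbaldehyde F5. F5 is prone to enolisation at C3 and β-elimination of the ring oxygen, so it is reduced at once with NaBH4 (MeOH, −20 °C). This bypasses 14 and rejoins the route at 15.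

Further compounds
F1 | step 5 | 1,4-dioxaspiro[4.5]decan-6-one | O=C1CCCCC12OCCO2
F2 | step 5 | (R)-7-[(1S,2R)-1-[(tert-butyldimethylsilyl)oxy]-1-(3,4-dimethoxyphenyl)-3-nitropropan-2-yl]-1,4-dioxaspiro[4.5]decan-6-one | COc1ccc([C@@H](O[Si](C)(C)C(C)(C)C)[C@@H](C[N+](=O)[O-])[C@H]2CCCC3(OCCO3)C2=O)cc1OC
F3 | step 5 | (R)-7-[(1S,2R)-1-(3,4-dimethoxyphenyl)-1-hydroxy-3-nitropropan-2-yl]-1,4-dioxaspiro[4.5]decan-6-one | COc1ccc([C@@H](O)[C@@H](C[N+](=O)[O-])[C@H]2CCCC3(OCCO3)C2=O)cc1OC
F4 | step 6 | (2S,3R)-2-(3,4-dimethoxyphenyl)-3-(nitromethyl)-6-(phenylselanyl)-3,4,5,6-tetrahydrobenzofuran-7(2H)-one (C6 epimers) | COc1ccc([C@H]2OC3=C(CCC([Se]c4ccccc4)C3=O)[C@@H]2C[N+](=O)[O-])cc1OC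
F5 | step 8 | (2S,3S)-2-(3,4-dimethoxyphenyl)-7-methoxy-2,3-dihydrobenzofuran-3-carbaldehyde | COc1ccc([C@H]2Oc3c(OC)cccc3[C@@H]2C=O)cc1OC
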